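**Retrosynthetic overview**

1. Locants: rings A/B (oxepanone/cyclohexane) carry 1-benzoxepine numbering (O1, C2–C5, C5a, C6–C9, C9a); rings C/D (seven-membered carbocycle/cyclopentane) carry azulene numbering (C1–C3, C3a, C4–C8, C8a). The ethano bridge is cut between its two CH2 groups: radical conjugate addition of an eastern primary iodide to a western 6-methylidene-7-ketone. The C7 carbinol, the C3 ketone and the ring C epoxide are finished after the union.
2. Ring A is closed in the key step by forming the ring-fusion bond C9a–C5a: an Ireland–Claisen rearrangement turns a 7-alkenyl-1,4-dioxepan-2-one (temporary lactone ring) into the oxepene. Ring B is then closed on it by aldol condensation (C8–C9).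
3. Enabling feature: C9a carries the ring A ether oxygen O1 and one hydrogen, and is bonded to the quaternary C5a, whose ring A neighbours C5–C4 run to the C3 carbonyl. With C9 raised to a carboxyl and C4=C5 as an alkene, the array C9–C9a–C5a–C5=C4 is a γ,δ-unsaturated α-alkoxy acid, and O1–C2–C3 is the tether that makes its allyl ester precursor a lactone. The extra oxidation level at C9, the alkene and the silyl ether at C3 are removed in steps 12–16, 29 and 30.
4. The lactone is assembled from prenol (Sharpless epoxide; C2, C3, C4), a (Z)-vinyl iodide (C5, C5a, its methyl, and an allyl arm that becomes C6–C8) and a glycolic acid unit (C9a, C9).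
5. Eastern half: a Diels–Alder reaction on cyclopentenone gives ring D cis-fused to a six-membered ring, which a one-carbon dibromocarbene ring expansion turns into ring C. Ring order: A (step 11), B (step 14); D (step 19), C (step 22); epoxide (step 31).

Key step: step 11

Assumption: reagents are taken to approach the cis-fused bicyclic eastern intermediates from the convex face (the face of the two ring-fusion hydrogens), and the (R)-configured oxazaborolidinium catalyst of step 19 is taken to give adduct 31 as drawn; otherwise its mirror-image catalyst is used.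

**Route**

Step 1
Reactants: 1 prop-2-yn-1-ol
Product: 3 (Z)-3-iodo-2-methylprop-2-en-1-ol, via cyclic alkenylmagnesium alkoxide 2 (not isolated)
Conditions: MeMgBr (2.5 equiv), CuI (10 mol%), THF, −10 °C to rt; then I2, −78 to 0 °C
Reagents that add atoms: methylmagnesium bromide, C[Mg]Br; iodine, II
Why: CuI-catalysed anti-carbomagnesiation of the propargylic alkoxide should give the chelated alkenylmagnesium species, which is iodinated with retention so that iodine ends cis to the CH2OH carbon.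

Step 2
Reactants: 3 (Z)-3-iodo-2-methylprop-2-en-1-ol
Product: 4 (Z)-3-bromo-1-iodo-2-methylprop-1-ene
Conditions: CBr4, PPh3, CH2Cl2, 0 °C
Reagents that add atoms: carbon tetrabromide, BrC(Br)(Br)Br
Why: Appel bromination of the primary allylic alcohol should proceed without touching the alkene geometry or the vinyl iodide.

Step 3
Reactants: 4 (Z)-3-bromo-1-iodo-2-methylprop-1-ene
Product: 5 (Z)-1-iodo-2-methylpenta-1,4-diene
Conditions: CH2=CHMgBr, CuI (10 mol%), THF, −40 to 0 °C
Reagents that add atoms: vinylmagnesium bromide, C=C[Mg]Br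
Why: Copper-catalysed allyl–vinyl cross-coupling should occur by direct displacement at the primary allylic carbon, since the alternative terminus carries the iodine and the vinyl iodide is inert at this temperature.

Step 4
Reactants: 6 3-methylbut-2-en-1-ol
Product: 7 [(2S)-3,3-dimethyloxiran-2-yl]methanol
Conditions: Ti(OiPr)4 (5 mol%), L-(+)-diethyl tartrate (6 mol%), t-BuOOH, 4 Å MS, CH2Cl2, −20 °C
Reagents that add atoms: tert-butyl hydroperoxide, CC(C)(C)OO
Why: Sharpless asymmetric epoxidation; the L-(+)-tartrate complex should deliver oxygen to the face that gives the (2S) epoxy alcohol.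

Step 5
Reactants: 7 [(2S)-3,3-dimethyloxiran-2-yl]methanol
Product: 8 (2R)-3,3-dimethyloxirane-2-carbaldehyde
Conditions: SO3·pyridine, DMSO, iPr2NEt, CH2Cl2, 0 °C
Reagents that add atoms: none
Why: Parikh–Doering oxidation is non-acidic and should leave the epoxide and its stereocentre intact (the descriptor changes only through priorities).

Step 6
Reactants: 5 (Z)-1-iodo-2-methylpenta-1,4-diene; 8 (2R)-3,3-dimethyloxirane-2-carbaldehyde
Product: 10 (1S,2Z)-1-[(2S)-3,3-dimethyloxiran-2-yl]-3-methylhexa-2,5-dien-1-ol, via dienyllithium 9 (not isolated)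
Conditions: 5, t-BuLi (2 equiv), Et2O, −78 °C; then 8, −78 °C
Reagents that add atoms: none
Why: Iodine–lithium exchange retains the alkene geometry, and Felkin–Anh addition to the α,β-epoxy aldehyde (epoxide C–O bond anti to the incoming nucleophile) should set the (1S) carbinol centre as the anti epoxy alcohol.

Step 7
Reactants: 10 (1S,2Z)-1-[(2S)-3,3-dimethyloxiran-2-yl]-3-methylhexa-2,5-dien-1-ol; 11 2-[(tert-butyldimethylsilyl)oxy]acetic acid
Product: 12 silyloxyacetate ester of 10
Conditions: DCC, DMAP (cat.), CH2Cl2, 0 °C to rt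
Reagents that add atoms: none
Why: Steglich esterification of the secondary allylic alcohol under neutral conditions should not disturb the epoxide or the carbinol centre.

Step 8
Reactants: 12 silyloxyacetate ester of 10
Product: 13 hydroxyacetate ester of 10
Conditions: Bu4NF, AcOH, THF, 0 °C
Reagents that add atoms: none
Why: Buffered fluoride desilylation of the primary silyl ether should free the glycolate hydroxyl without ester cleavage or epoxide opening.

Step 9
Reactants: 13 hydroxyacetate ester of 10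
Product: 14 (6S,7S)-6-hydroxy-5,5-dimethyl-7-[(1Z)-2-methylpenta-1,4-dien-1-yl]-1,4-dioxepan-2-one
Conditions: (+)-camphor-10-sulfonic acid (10 mol%), CH2Cl2, 0 °C
Reagents that add atoms: none
Why: Acid-catalysed intramolecular epoxide opening in the 7-endo mode: the glycolate hydroxyl should attack the tertiary epoxide carbon (the better cation, and remote from the electron-poor ester-bearing carbon), which makes the hindered tertiary ether and leaves the secondary C–O bond and its configuration untouched.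

Step 10
Reactants: 14 hydroxy dioxepanone
Product: 15 (6S,7S)-6-[(tert-butyldimethylsilyl)oxy]-5,5-dimethyl-7-[(1Z)-2-methylpenta-1,4-dien-1-yl]-1,4-dioxepan-2-one
Conditions: t-BuMe2SiOTf, 2,6-lutidine, CH2Cl2, −78 to 0 °C
Reagents that add atoms: tert-butyldimethylsilyl trifluoromethanesulfonate, CC(C)(C)[Si](C)(C)OS(=O)(=O)C(F)(F)F
Why: Silylation of the hindered secondary alcohol with the silyl triflate masks the future C3 carbonyl oxygen through to step 29.

Step 11
Reactants: 15 silyloxy dioxepanone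
Product: 19 methyl (2S,3S,6S)-3-allyl-6-[(tert-butyldimethylsilyl)oxy]-3,7,7-trimethyl-2,3,6,7-tetrahydrooxepine-2-carboxylate, via silyl ketene acetal 16 (not isolated), via silyl ester 17 (not isolated), via carboxylic acid 18 (not isolated)
Conditions: KN(SiMe3)2, Me3SiCl, Et3N, THF, −78 °C; toluene, 80 °C; 1 M HCl; then Me3SiCHN2, MeOH/toluene, 0 °C
Reagents that add atoms: (trimethylsilyl)diazomethane, C[Si](C)(C)C=[N+]=[N-]
Why: KN(SiMe3)2 removes a proton from the only acidic position (the O–CH2–C=O group) and in-situ silylation gives the ring-constrained silyl ketene acetal 16, which on warming should undergo a [3,3]-sigmatropic Ireland–Claisen shift: the lactone C–O bond at the allylic carbinol carbon breaks as the oxepine C2–C3 bond (C9a–C5a of the target) forms. The closest known reaction type is the Ireland–Claisen rearrangement of 6-alkenyl-1,4-dioxan-2-ones to dihydropyran-2-carboxylic acids and of alkenyl lactones to cycloalkenecarboxylic acids; the substrate here is the seven-membered homologue. Ring A is closed by a pericyclic ring transposition: the O–C(CH3)2–CH(OSi) bridge that links the ester α-carbon to the carbinol carbon in the lactone becomes part of the oxepene, whose C4=C5 bond is cis because the short bridge allows only a boat-like transition state. Oxepine C2 (later C9a) is set by that boat geometry with the ring oxygen on the inside; the quaternary C3 (later C5a) is set by suprafacial transfer from the (7S) carbinol centre across the (Z)-alkene, which places the allyl arm cis and the methyl trans to the departing oxygen; the silyl ether centre is untouched. The step needs chemoselective enolisation (secured by the single α-alkoxy CH2 group and by trapping with Me3SiCl before ketene extrusion), the boat rather than a chair pathway (secured by the bridge) and a defined alkene geometry (secured in steps 1, 3 and 6).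

Step 12
Reactants: 19 oxepene methyl ester
Product: 20 (2S,3S,6S)-3-allyl-6-[(tert-butyldimethylsilyl)oxy]-3,7,7-trimethyl-2,3,6,7-tetrahydrooxepine-2-carbaldehyde
Conditions: iBu2AlH, CH2Cl2, −78 °C
Reagents that add atoms: none
Why: Half-reduction of the α-alkoxy ester should stop at the aldehyde because the chelated tetrahedral aluminium intermediate survives until work-up.

Step 13
Reactants: 20 oxepene aldehyde
Product: 21 (2S,3S,6S)-6-[(tert-butyldimethylsilyl)oxy]-3,7,7-trimethyl-3-(2-oxopropyl)-2,3,6,7-tetrahydrooxepine-2-carbaldehyde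
Conditions: PdCl2 (10 mol%), CuCl, O2 (1 atm), DMF/H2O, rt
Reagents that add atoms: water, O
Why: Wacker oxidation should convert only the terminal alkene into the methyl ketone, since the cis-disubstituted ring alkene next to a quaternary carbon is unreactive under these conditions.

Step 14
Reactants: 21 keto aldehyde
Product: 22 (3S,5aS,9aR)-3-[(tert-butyldimethylsilyl)oxy]-2,2,5a-trimethyl-3,5a,6,9a-tetrahydro-1-benzoxepin-7(2H)-one
Conditions: KOH, MeOH, 0 °C
Reagents that add atoms: none
Why: Intramolecular aldol condensation closes ring B: only the methyl-ketone enolate reaches the aldehyde through a six-membered ring, dehydration gives the enone, and the short cold exposure to base is meant to keep the α-alkoxy aldehyde centre (C9a) from epimerising before it is locked in the trans-fused bicycle.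

Step 15
Reactants: 22 bicyclic dienone
Product: 24 (3S,5aR,6R,9aR)-6-[(benzyloxy)methyl]-3-[(tert-butyldimethylsilyl)oxy]-2,2,5a-trimethyl-3,5a,6,9a-tetrahydro-1-benzoxepin-7(2H)-one, via lithium enolate 23 (not isolated)
Conditions: LiN(iPr)2, THF, −78 °C; then BnOCH2Cl
Reagents that add atoms: benzyl chloromethyl ether, ClCOCc1ccccc1
Why: Kinetic deprotonation of the enone gives the cross-conjugated α′-enolate, so the enone double bond blocks C8 and the one-carbon unit goes to C6; the new C6 centre (alkylation anti to the axial 5a-methyl expected) is erased in step 17.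

Step 16
Reactants: 24 benzyloxymethyl dienone
Product: 25 (3S,5aR,6R,9aR)-3-[(tert-butyldimethylsilyl)oxy]-6-(hydroxymethyl)-2,2,5a-trimethyloctahydro-1-benzoxepin-7(2H)-one
Conditions: H2 (1 atm), 10% Pd/C, EtOAc, rt
Reagents that add atoms: none
Why: Heterogeneous hydrogenation should saturate both ring alkenes (no new stereocentre) and hydrogenolyse the benzyl ether in one operation, before any eastern alkene is present.

Step 17
Reactants: 25 hydroxymethyl ketone
Product: 27 (3S,5aR,9aR)-3-[(tert-butyldimethylsilyl)oxy]-2,2,5a-trimethyl-6-methylideneoctahydro-1-benzoxepin-7(2H)-one, via mesylate 26 (not isolated)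
Conditions: MsCl, Et3N, CH2Cl2, 0 °C; then DBU, rt
Reagents that add atoms: none
Why: Mesylation of the β-hydroxy ketone and E1cB elimination should give the α-methylene ketone at C6.

Step 18
Reactants: 28 4-methylpent-1-en-3-one
Product: 29 tert-butyldimethyl[(4-methylpenta-1,3-dien-3-yl)oxy]silane
Conditions: t-BuMe2SiOTf, Et3N, CH2Cl2, 0 °C
Reagents that add atoms: tert-butyldimethylsilyl trifluoromethanesulfonate, CC(C)(C)[Si](C)(C)OS(=O)(=O)C(F)(F)F
Why: Soft enolisation can only occur toward the isopropyl methine, so a single 2-silyloxy diene with a dimethyl-substituted terminus should form.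

Step 19
Reactants: 29 silyloxy diene; 30 cyclopent-2-en-1-one
Product: 31 (3aR,7aR)-5-[(tert-butyldimethylsilyl)oxy]-4,4-dimethyl-2,3,3a,4,7,7a-hexahydro-1H-inden-1-one
Conditions: (R)-B-(o-tolyl)-diphenylprolinol oxazaborolidine·HN(SO2CF3)2 (20 mol%), CH2Cl2, −40 °C
Reagents that add atoms: none
Why: Catalytic enantioselective Diels–Alder reaction: the nucleophilic CMe2 terminus of the silyloxy diene should bond to the enone β-carbon, suprafacial addition makes the ring fusion cis, and the chiral boron Lewis acid selects the enone face, which sets C3a and C7a.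

Step 20
Reactants: 31 cis-hydrindenone adduct
Product: 32 (1R,3aR,7aR)-5-[(tert-butyldimethylsilyl)oxy]-1,4,4-trimethyl-2,3,3a,4,7,7a-hexahydro-1H-inden-1-ol
Conditions: MeAl(OAr)2 (Ar = 2,6-tBu2-4-MeC6H2), MeLi, toluene, −78 °C
Reagents that add atoms: methyllithium, C[Li]
Why: The bulky aluminium phenoxide complexes the ketone from the open convex face, so methyllithium should attack from the concave face and leave the hydroxyl cis to the ring-fusion hydrogens (1R); the silyl enol ether is inert to methyllithium at this temperature.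

Step 21
Reactants: 32 tertiary alcohol
Product: 33 tert-butyldimethyl{[(1R,3aR,7aR)-1,4,4-trimethyl-1-[(triethylsilyl)oxy]-2,3,3a,4,7,7a-hexahydro-1H-inden-5-yl]oxy}silane
Conditions: Et3SiOTf, 2,6-lutidine, CH2Cl2, 0 °C
Reagents that add atoms: triethylsilyl trifluoromethanesulfonate, CC[Si](CC)(CC)OS(=O)(=O)C(F)(F)F
Why: Silylation protects the tertiary alcohol from the dihalocarbene and the later organometallic steps.

Step 22
Reactants: 33 bis-silyl ether
Product: 35 (1R,3aR,8aR)-6-bromo-1,4,4-trimethyl-1-[(triethylsilyl)oxy]-2,3,3a,4,8,8a-hexahydroazulen-5(1H)-one, via dibromocyclopropane 34 (not isolated)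
Conditions: CHBr3, KOtBu, pentane, −20 to 0 °C; then toluene, 100 °C
Reagents that add atoms: bromoform, BrC(Br)Br
Why: Dibromocarbene adds to the electron-rich silyl enol ether, and electrocyclic opening of the silyloxy dibromocyclopropane with loss of bromide and the silyl group should give the ring-expanded 2-bromo enone; the gem-dimethyl carbon fixes the regiochemistry and no stereocentre is affected.

Step 23
Reactants: 35 bromo enone
Product: 36 (1R,3aR,8aR)-1,4,4,6-tetramethyl-1-[(triethylsilyl)oxy]-2,3,3a,4,8,8a-hexahydroazulen-5(1H)-one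
Conditions: MeB(OH)2, Pd(OAc)2 (5 mol%), SPhos, K3PO4, toluene/H2O, 80 °C
Reagents that add atoms: methylboronic acid, CB(O)O
Why: Suzuki–Miyaura methylation of the 2-bromo enone should place the ring C methyl on the alkene carbon.

Step 24
Reactants: 36 methyl enone
Product: 37 triethyl{[(1R,3aR,8aR)-1,4,4,6-tetramethyl-5-methylidene-1,2,3,3a,4,5,8,8a-octahydroazulen-1-yl]oxy}silane
Conditions: Cp2TiMe2, toluene, 75 °C
Reagents that add atoms: dimethyltitanocene, C[Ti](C)(C1C=CC=C1)C1C=CC=C1
Why: Petasis methylenation is non-basic and should convert the hindered, γ-enolisable enone carbonyl into the exocyclic alkene.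

Step 25
Reactants: 37 exocyclic diene
Product: 39 [(1R,3aR,5S,8aR)-1,4,4,6-tetramethyl-1-[(triethylsilyl)oxy]-1,2,3,3a,4,5,8,8a-octahydroazulen-5-yl]methanol, via alkylborane 38 (not isolated)
Conditions: 9-BBN-H, THF, 0 °C to rt; then NaOH, H2O2
Reagents that add atoms: hydrogen peroxide, OO
Why: Hydroboration–oxidation: 9-BBN should add only to the 1,1-disubstituted exocyclic alkene with boron on the CH2 carbon, delivering hydrogen to C5 from the convex face and so placing the CH2OH group trans to the ring-fusion hydrogens (5S).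

Step 26
Reactants: 39 primary alcohol
Product: 40 triethyl{[(1R,3aR,5S,8aR)-5-(iodomethyl)-1,4,4,6-tetramethyl-1,2,3,3a,4,5,8,8a-octahydroazulen-1-yl]oxy}silane
Conditions: I2, PPh3, imidazole, CH2Cl2, 0 °C
Reagents that add atoms: iodine, II
Why: Appel-type iodination of the primary alcohol should leave the adjacent stereocentre and the silyl ether untouched.

Step 27
Reactants: 40 primary iodide; 27 methylidene ketone
Product: 41 (3S,5aR,6R,9aR)-3-[(tert-butyldimethylsilyl)oxy]-2,2,5a-trimethyl-6-{2-[(1R,3aR,5S,8aR)-1,4,4,6-tetramethyl-1-[(triethylsilyl)oxy]-1,2,3,3a,4,5,8,8a-octahydroazulen-5-yl]ethyl}octahydro-1-benzoxepin-7(2H)-one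
Conditions: (Me3Si)3SiH, AIBN (cat.), toluene, 80 °C
Reagents that add atoms: none
Why: Giese reaction: the primary radical from 40 should add to the terminal carbon of the α-methylene ketone to form the ethano bridge, and the α-keto radical takes hydrogen axially, anti to the axial 5a-methyl, giving the equatorial side chain (6R), which is also the thermodynamic epimer.

Step 28
Reactants: 41 coupled ketone
Product: 42 (3S,5aR,6R,7S,9aR)-3-[(tert-butyldimethylsilyl)oxy]-2,2,5a,7-tetramethyl-6-{2-[(1R,3aR,5S,8aR)-1,4,4,6-tetramethyl-1-[(triethylsilyl)oxy]-1,2,3,3a,4,5,8,8a-octahydroazulen-5-yl]ethyl}decahydro-1-benzoxepin-7-ol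
Conditions: MeLi, CeCl3, THF, −78 °C
Reagents that add atoms: methyllithium, C[Li]
Why: The non-basic organocerium reagent should add to the enolisable ketone from the equatorial direction, because the axial path is blocked by the syn-axial 5a-methyl, giving the axial hydroxyl and equatorial methyl (7S).

Step 29
Reactants: 42 coupled tertiary alcohol
Product: 43 (3S,5aR,6R,7S,9aR)-6-{2-[(1R,3aR,5S,8aR)-1-hydroxy-1,4,4,6-tetramethyl-1,2,3,3a,4,5,8,8a-octahydroazulen-5-yl]ethyl}-2,2,5a,7-tetramethyldecahydro-1-benzoxepine-3,7-diol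
Conditions: Bu4NF, THF, 50 °C
Reagents that add atoms: none
Why: Fluoride should remove both silyl ethers in one operation.

Step 30
Reactants: 43 triol
Product: 44 (5aR,6R,7S,9aR)-7-hydroxy-6-{2-[(1R,3aR,5S,8aR)-1-hydroxy-1,4,4,6-tetramethyl-1,2,3,3a,4,5,8,8a-octahydroazulen-5-yl]ethyl}-2,2,5a,7-tetramethyloctahydro-1-benzoxepin-3(2H)-one
Conditions: Dess–Martin periodinane, NaHCO3, CH2Cl2, 0 °C to rt
Reagents that add atoms: none
Why: Dess–Martin oxidation should convert the only secondary alcohol into the C3 ketone while the two tertiary alcohols and the trisubstituted alkene stay untouched.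

Step 31
Reactants: 44 keto diol
Product: 46 target CNP0259752.1, via bromohydrin 45 (not isolated)
Conditions: NBS, THF/H2O, 0 °C; then K2CO3, MeOH, rt
Reagents that add atoms: water, O
Why: Bromohydrin formation and ring closure: the bromonium ion should form on the convex face, water opens it anti at the tertiary alkene carbon, and carbonate closes the epoxide with inversion at the CHBr carbon, so the oxygen ends on the face of ring D and of the C5 side chain, as the target requires.

**Compound list**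

1 | prop-2-yn-1-ol | C#CCO | starting material
2 | 4-methyl-2,5-dihydro-1,2-oxamagnesole (cyclic (Z)-alkenylmagnesium alkoxide) | CC1=C[Mg]OC1 | intermediate
3 | (Z)-3-iodo-2-methylprop-2-en-1-ol | OC/C(C)=C\I | intermediate
4 | (Z)-3-bromo-1-iodo-2-methylprop-1-ene | BrC/C(C)=C\I | intermediate
5 | (Z)-1-iodo-2-methylpenta-1,4-diene | C=CC/C(C)=C\I | intermediate
6 | 3-methylbut-2-en-1-ol | CC(C)=CCO | starting material
7 | [(2S)-3,3-dimethyloxiran-2-yl]methanol | CC1(C)O[C@H]1CO | intermediate
8 | (2R)-3,3-dimethyloxirane-2-carbaldehyde | CC1(C)O[C@H]1C=O | intermediate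
9 | [(1Z)-2-methylpenta-1,4-dien-1-yl]lithium | C=CC/C(C)=C\[Li] | intermediate
10 | (1S,2Z)-1-[(2S)-3,3-dimethyloxiran-2-yl]-3-methylhexa-2,5-dien-1-ol | CC1(C)O[C@H]1[C@@H](O)/C=C(/C)CC=C | intermediate
11 | 2-[(tert-butyldimethylsilyl)oxy]acetic acid | OC(=O)CO[Si](C)(C)C(C)(C)C | starting material
12 | (1S,2Z)-1-[(2S)-3,3-dimethyloxiran-2-yl]-3-methylhexa-2,5-dien-1-yl 2-[(tert-butyldimethylsilyl)oxy]acetate | CC1(C)O[C@H]1[C@@H](OC(=O)CO[Si](C)(C)C(C)(C)C)/C=C(/C)CC=C | intermediate
13 | (1S,2Z)-1-[(2S)-3,3-dimethyloxiran-2-yl]-3-methylhexa-2,5-dien-1-yl 2-hydroxyacetate | CC1(C)O[C@H]1[C@@H](OC(=O)CO)/C=C(/C)CC=C | intermediate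
14 | (6S,7S)-6-hydroxy-5,5-dimethyl-7-[(1Z)-2-methylpenta-1,4-dien-1-yl]-1,4-dioxepan-2-one | O=C1COC(C)(C)[C@@H](O)[C@H](/C=C(/C)CC=C)O1 | intermediate
15 | (6S,7S)-6-[(tert-butyldimethylsilyl)oxy]-5,5-dimethyl-7-[(1Z)-2-methylpenta-1,4-dien-1-yl]-1,4-dioxepan-2-one | O=C1COC(C)(C)[C@@H](O[Si](C)(C)C(C)(C)C)[C@H](/C=C(/C)CC=C)O1 | intermediate
16 | (6S,7S)-6-[(tert-butyldimethylsilyl)oxy]-5,5-dimethyl-7-[(1Z)-2-methylpenta-1,4-dien-1-yl]-2-[(trimethylsilyl)oxy]-6,7-dihydro-5H-1,4-dioxepine | C[Si](C)(C)OC1=COC(C)(C)[C@@H](O[Si](C)(C)C(C)(C)C)[C@H](/C=C(/C)CC=C)O1 | intermediate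
17 | trimethylsilyl (2S,3S,6S)-3-allyl-6-[(tert-butyldimethylsilyl)oxy]-3,7,7-trimethyl-2,3,6,7-tetrahydrooxepine-2-carboxylate | C[Si](C)(C)OC(=O)[C@H]1OC(C)(C)[C@@H](O[Si](C)(C)C(C)(C)C)C=C[C@]1(C)CC=C | intermediate
18 | (2S,3S,6S)-3-allyl-6-[(tert-butyldimethylsilyl)oxy]-3,7,7-trimethyl-2,3,6,7-tetrahydrooxepine-2-carboxylic acid | OC(=O)[C@H]1OC(C)(C)[C@@H](O[Si](C)(C)C(C)(C)C)C=C[C@]1(C)CC=C | intermediate
19 | methyl (2S,3S,6S)-3-allyl-6-[(tert-butyldimethylsilyl)oxy]-3,7,7-trimethyl-2,3,6,7-tetrahydrooxepine-2-carboxylate | COC(=O)[C@H]1OC(C)(C)[C@@H](O[Si](C)(C)C(C)(C)C)C=C[C@]1(C)CC=C | intermediate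
20 | (2S,3S,6S)-3-allyl-6-[(tert-butyldimethylsilyl)oxy]-3,7,7-trimethyl-2,3,6,7-tetrahydrooxepine-2-carbaldehyde | O=C[C@H]1OC(C)(C)[C@@H](O[Si](C)(C)C(C)(C)C)C=C[C@]1(C)CC=C | intermediate
21 | (2S,3S,6S)-6-[(tert-butyldimethylsilyl)oxy]-3,7,7-trimethyl-3-(2-oxopropyl)-2,3,6,7-tetrahydrooxepine-2-carbaldehyde | O=C[C@H]1OC(C)(C)[C@@H](O[Si](C)(C)C(C)(C)C)C=C[C@]1(C)CC(C)=O | intermediate
22 | (3S,5aS,9aR)-3-[(tert-butyldimethylsilyl)oxy]-2,2,5a-trimethyl-3,5a,6,9a-tetrahydro-1-benzoxepin-7(2H)-one (trans-fused; silyloxy group cis to the angular methyl) | O=C1C=C[C@H]2OC(C)(C)[C@@H](O[Si](C)(C)C(C)(C)C)C=C[C@]2(C)C1 | intermediate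
23 | lithium 6,7-enolate of 22 (cross-conjugated dienolate; stereocentres as in 22) | [Li]OC1C=C[C@H]2OC(C)(C)[C@@H](O[Si](C)(C)C(C)(C)C)C=C[C@]2(C)C=1 | intermediate
24 | (3S,5aR,6R,9aR)-6-[(benzyloxy)methyl]-3-[(tert-butyldimethylsilyl)oxy]-2,2,5a-trimethyl-3,5a,6,9a-tetrahydro-1-benzoxepin-7(2H)-one (expected major C6 epimer) | O=C1C=C[C@H]2OC(C)(C)[C@@H](O[Si](C)(C)C(C)(C)C)C=C[C@]2(C)[C@@H]1COCc1ccccc1 | intermediate
25 | (3S,5aR,6R,9aR)-3-[(tert-butyldimethylsilyl)oxy]-6-(hydroxymethyl)-2,2,5a-trimethyloctahydro-1-benzoxepin-7(2H)-one | O=C1CC[C@H]2OC(C)(C)[C@@H](O[Si](C)(C)C(C)(C)C)CC[C@]2(C)[C@@H]1CO | intermediate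
26 | methanesulfonate of 25 (stereocentres as in 25) | O=C1CC[C@H]2OC(C)(C)[C@@H](O[Si](C)(C)C(C)(C)C)CC[C@]2(C)[C@@H]1COS(C)(=O)=O | intermediate
27 | (3S,5aR,9aR)-3-[(tert-butyldimethylsilyl)oxy]-2,2,5a-trimethyl-6-methylideneoctahydro-1-benzoxepin-7(2H)-one | C=C1C(=O)CC[C@H]2OC(C)(C)[C@@H](O[Si](C)(C)C(C)(C)C)CC[C@]12C | intermediate
28 | 4-methylpent-1-en-3-one | C=CC(=O)C(C)C | starting material
29 | tert-butyldimethyl[(4-methylpenta-1,3-dien-3-yl)oxy]silane | C=CC(O[Si](C)(C)C(C)(C)C)=C(C)C | intermediate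
30 | cyclopent-2-en-1-one | O=C1C=CCC1 | starting material
31 | (3aR,7aR)-5-[(tert-butyldimethylsilyl)oxy]-4,4-dimethyl-2,3,3a,4,7,7a-hexahydro-1H-inden-1-one (cis-fused) | O=C1CC[C@@H]2[C@H]1CC=C(O[Si](C)(C)C(C)(C)C)C2(C)C | intermediate
32 | (1R,3aR,7aR)-5-[(tert-butyldimethylsilyl)oxy]-1,4,4-trimethyl-2,3,3a,4,7,7a-hexahydro-1H-inden-1-ol (hydroxyl cis to the ring-fusion hydrogens) | C[C@@]1(O)CC[C@@H]2[C@H]1CC=C(O[Si](C)(C)C(C)(C)C)C2(C)C | intermediate
33 | tert-butyldimethyl{[(1R,3aR,7aR)-1,4,4-trimethyl-1-[(triethylsilyl)oxy]-2,3,3a,4,7,7a-hexahydro-1H-inden-5-yl]oxy}silane | C[C@@]1(O[Si](CC)(CC)CC)CC[C@@H]2[C@H]1CC=C(O[Si](C)(C)C(C)(C)C)C2(C)C | intermediate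
34 | dibromocyclopropane adduct of 33 across its enol ether double bond (mixture at the two new ring carbons; other centres as in 33) | C[C@@]1(O[Si](CC)(CC)CC)CC[C@@H]2[C@H]1CC1C(Br)(Br)C1(O[Si](C)(C)C(C)(C)C)C2(C)C | intermediate
35 | (1R,3aR,8aR)-6-bromo-1,4,4-trimethyl-1-[(triethylsilyl)oxy]-2,3,3a,4,8,8a-hexahydroazulen-5(1H)-one | C[C@@]1(O[Si](CC)(CC)CC)CC[C@@H]2[C@H]1CC=C(Br)C(=O)C2(C)C | intermediate
36 | (1R,3aR,8aR)-1,4,4,6-tetramethyl-1-[(triethylsilyl)oxy]-2,3,3a,4,8,8a-hexahydroazulen-5(1H)-one | C[C@@]1(O[Si](CC)(CC)CC)CC[C@@H]2[C@H]1CC=C(C)C(=O)C2(C)C | intermediate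
37 | triethyl{[(1R,3aR,8aR)-1,4,4,6-tetramethyl-5-methylidene-1,2,3,3a,4,5,8,8a-octahydroazulen-1-yl]oxy}silane | C[C@@]1(O[Si](CC)(CC)CC)CC[C@@H]2[C@H]1CC=C(C)C(=C)C2(C)C | intermediate
38 | 9-{[(1R,3aR,5S,8aR)-1,4,4,6-tetramethyl-1-[(triethylsilyl)oxy]-1,2,3,3a,4,5,8,8a-octahydroazulen-5-yl]methyl}-9-borabicyclo[3.3.1]nonane | C[C@@]1(O[Si](CC)(CC)CC)CC[C@@H]2[C@H]1CC=C(C)[C@H](CB1C3CCCC1CCC3)C2(C)C | intermediate
39 | [(1R,3aR,5S,8aR)-1,4,4,6-tetramethyl-1-[(triethylsilyl)oxy]-1,2,3,3a,4,5,8,8a-octahydroazulen-5-yl]methanol | C[C@@]1(O[Si](CC)(CC)CC)CC[C@@H]2[C@H]1CC=C(C)[C@H](CO)C2(C)C | intermediate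
40 | triethyl{[(1R,3aR,5S,8aR)-5-(iodomethyl)-1,4,4,6-tetramethyl-1,2,3,3a,4,5,8,8a-octahydroazulen-1-yl]oxy}silane | C[C@@]1(O[Si](CC)(CC)CC)CC[C@@H]2[C@H]1CC=C(C)[C@H](CI)C2(C)C | intermediate
41 | (3S,5aR,6R,9aR)-3-[(tert-butyldimethylsilyl)oxy]-2,2,5a-trimethyl-6-{2-[(1R,3aR,5S,8aR)-1,4,4,6-tetramethyl-1-[(triethylsilyl)oxy]-1,2,3,3a,4,5,8,8a-octahydroazulen-5-yl]ethyl}octahydro-1-benzoxepin-7(2H)-one | C[C@@]1(O[Si](CC)(CC)CC)CC[C@@H]2[C@H]1CC=C(C)[C@H](CC[C@H]1C(=O)CC[C@H]3OC(C)(C)[C@@H](O[Si](C)(C)C(C)(C)C)CC[C@]13C)C2(C)C | intermediate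
42 | (3S,5aR,6R,7S,9aR)-3-[(tert-butyldimethylsilyl)oxy]-2,2,5a,7-tetramethyl-6-{2-[(1R,3aR,5S,8aR)-1,4,4,6-tetramethyl-1-[(triethylsilyl)oxy]-1,2,3,3a,4,5,8,8a-octahydroazulen-5-yl]ethyl}decahydro-1-benzoxepin-7-ol | C[C@@]1(O[Si](CC)(CC)CC)CC[C@@H]2[C@H]1CC=C(C)[C@H](CC[C@H]1[C@@](C)(O)CC[C@H]3OC(C)(C)[C@@H](O[Si](C)(C)C(C)(C)C)CC[C@]13C)C2(C)C | intermediate
43 | (3S,5aR,6R,7S,9aR)-6-{2-[(1R,3aR,5S,8aR)-1-hydroxy-1,4,4,6-tetramethyl-1,2,3,3a,4,5,8,8a-octahydroazulen-5-yl]ethyl}-2,2,5a,7-tetramethyldecahydro-1-benzoxepine-3,7-diol | C[C@@]1(O)CC[C@@H]2[C@H]1CC=C(C)[C@H](CC[C@H]1[C@@](C)(O)CC[C@H]3OC(C)(C)[C@@H](O)CC[C@]13C)C2(C)C | intermediate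
44 | (5aR,6R,7S,9aR)-7-hydroxy-6-{2-[(1R,3aR,5S,8aR)-1-hydroxy-1,4,4,6-tetramethyl-1,2,3,3a,4,5,8,8a-octahydroazulen-5-yl]ethyl}-2,2,5a,7-tetramethyloctahydro-1-benzoxepin-3(2H)-one | C[C@@]1(O)CC[C@@H]2[C@H]1CC=C(C)[C@H](CC[C@H]1[C@@](C)(O)CC[C@H]3OC(C)(C)C(=O)CC[C@]13C)C2(C)C | intermediate
45 | bromohydrin of 44: ring C carries the tertiary hydroxyl at azulene C6 on the face of ring D and bromine at C7 trans to it (other centres as in 44) | C[C@@]1(O)CC[C@@H]2[C@H]1C[C@@H](Br)[C@](C)(O)[C@H](CC[C@H]1[C@@](C)(O)CC[C@H]3OC(C)(C)C(=O)CC[C@]13C)C2(C)C | intermediate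
46 | CNP0259752.1: (5aR,6R,7S,9aR)-7-hydroxy-2,2,5a,7-tetramethyl-3-oxo-octahydro-1-benzoxepine carrying at C6 a 2-[(1R,3aR,5R,6R,7S,8aR)-6,7-epoxy-1-hydroxy-1,4,4,6-tetramethyldecahydroazulen-5-yl]ethyl group | CC1(C)O[C@@H]2CC[C@](C)(O)[C@H](CC[C@@H]3C(C)(C)[C@@H]4CC[C@@](C)(O)[C@@H]4C[C@@H]4O[C@@]43C)[C@@]2(C)CCC1=O | target

**Totals**

Total step count: 31. Longest linear sequence: 20 steps (steps 1–3, 6–17 and 27–31).

**Steps most likely to fail**

Step 11 (Ireland–Claisen ring closure). The sigmatropic shift may be too slow, because in the bridged boat the allyl-bearing alkene terminus must fold under the lactone ring; ketene extrusion from the enolate or C-silylation could then overtake it. The fallback sets out from 15 and returns at 19. Methanolysis of the lactone (K2CO3, MeOH, 0 °C) should give hydroxy ester F1, and MnO2 oxidation of the allylic alcohol the (Z)-enone F2. A base-mediated intramolecular Michael addition of the alkoxyacetate enolate to the β,β-disubstituted enone (Cs2CO3 or catalytic KOtBu, THF) would close the same ring through the same bond and give keto ester F3. The ester-bearing carbon can equilibrate to the isomer with the ester trans to the allyl group, and the two configurations at the quaternary carbon are diastereomers because of the silyloxy centre, so they can be separated. Kinetic enol triflate formation toward the ring CH2 group (KN(SiMe3)2, PhN(SO2CF3)2) would give enol triflate F4, and reduction of the triflate (Pd(OAc)2, PPh3, HCO2H, Bu3N, DMF, 60 °C) would give 19.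

Step 9 (7-endo epoxide opening). Participation of the ester carbonyl oxygen in the opening of the protonated epoxide (acyloxonium formation and acyl migration), or 6-exo attack at the secondary carbon, could compete with closure of the seven-membered ring. The fallback sets out from 10 and returns at 15. Silylation (Et3SiOTf, 2,6-lutidine) should give triethylsilyl ether F5. Intermolecular opening of the epoxide at its tertiary carbon with methyl glycolate (BF3·OEt2 cat., CH2Cl2, −40 °C) would give hydroxy ether F6, and silylation (t-BuMe2SiOTf, 2,6-lutidine) bis-silyl ether F7. Saponification with an acidic work-up that also removes the triethylsilyl group (LiOH, THF/H2O; 1 M HCl) would give hydroxy acid F8, and lactonisation through the 2,4,6-trichlorobenzoyl mixed anhydride (Et3N, then DMAP, toluene, high dilution) would give 15.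

Step 19 (enantioselective Diels–Alder reaction). Bond formation at the tetrasubstituted enol ether terminus may be sluggish, so that a stepwise Mukaiyama–Michael pathway with poor facial control takes over and the enantiomeric purity of the eastern half is lost. The fallback sets out from 29 and returns at 31, with absolute configuration taken from the chiral pool. A Lewis-acid-promoted Diels–Alder reaction (AlBr3/AlMe3, toluene/CH2Cl2, −10 °C) of 29 with commercial (4S)-4-[(tert-butyldimethylsilyl)oxy]cyclopent-2-en-1-one (O=C1C=C[C@@H](O[Si](C)(C)C(C)(C)C)C1) should occur anti to the silyloxy group and give bis-silyloxy adduct F9. β-Elimination of the silanol (DBU, CH2Cl2) would give enone F10, and conjugate reduction with [(Ph3P)CuH]6 (benzene, H2O) would give 31.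

Further compounds
F1 | step 11 | methyl 2-{[(3S,4S,5Z)-3-[(tert-butyldimethylsilyl)oxy]-4-hydroxy-2,6-dimethylnona-5,8-dien-2-yl]oxy}acetate | COC(=O)COC(C)(C)[C@@H](O[Si](C)(C)C(C)(C)C)[C@@H](O)/C=C(/C)CC=C
F2 | step 11 | methyl 2-{[(3R,5Z)-3-[(tert-butyldimethylsilyl)oxy]-2,6-dimethyl-4-oxonona-5,8-dien-2-yl]oxy}acetate | COC(=O)COC(C)(C)[C@@H](O[Si](C)(C)C(C)(C)C)C(=O)/C=C(/C)CC=C
F3 | step 11 | methyl (2S,3S,6R)-3-allyl-6-[(tert-butyldimethylsilyl)oxy]-3,7,7-trimethyl-5-oxooxepane-2-carboxylate | COC(=O)[C@H]1OC(C)(C)[C@@H](O[Si](C)(C)C(C)(C)C)C(=O)C[C@]1(C)CC=C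
F4 | step 11 | methyl 3-allyl-6-[(tert-butyldimethylsilyl)oxy]-3,7,7-trimethyl-5-{[(trifluoromethyl)sulfonyl]oxy}-2,3,6,7-tetrahydrooxepine-2-carboxylate (stereocentres as in 19) | COC(=O)[C@H]1OC(C)(C)[C@@H](O[Si](C)(C)C(C)(C)C)C(OS(=O)(=O)C(F)(F)F)=C[C@]1(C)CC=C
F5 | step 9 | triethyl{[(1S,2Z)-1-[(2S)-3,3-dimethyloxiran-2-yl]-3-methylhexa-2,5-dien-1-yl]oxy}silane | CC1(C)O[C@H]1[C@@H](O[Si](CC)(CC)CC)/C=C(/C)CC=C
F6 | step 9 | methyl 2-{[(3S,4S,5Z)-3-hydroxy-2,6-dimethyl-4-[(triethylsilyl)oxy]nona-5,8-dien-2-yl]oxy}acetate | COC(=O)COC(C)(C)[C@@H](O)[C@@H](O[Si](CC)(CC)CC)/C=C(/C)CC=C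
F7 | step 9 | methyl 2-{[(3S,4S,5Z)-3-[(tert-butyldimethylsilyl)oxy]-2,6-dimethyl-4-[(triethylsilyl)oxy]nona-5,8-dien-2-yl]oxy}acetate | COC(=O)COC(C)(C)[C@@H](O[Si](C)(C)C(C)(C)C)[C@@H](O[Si](CC)(CC)CC)/C=C(/C)CC=C
F8 | step 9 | 2-{[(3S,4S,5Z)-3-[(tert-butyldimethylsilyl)oxy]-4-hydroxy-2,6-dimethylnona-5,8-dien-2-yl]oxy}acetic acid | OC(=O)COC(C)(C)[C@@H](O[Si](C)(C)C(C)(C)C)[C@@H](O)/C=C(/C)CC=C
F9 | step 19 | (3S,3aR,7aR)-3,5-bis[(tert-butyldimethylsilyl)oxy]-4,4-dimethyl-2,3,3a,4,7,7a-hexahydro-1H-inden-1-one | O=C1C[C@H](O[Si](C)(C)C(C)(C)C)[C@@H]2[C@H]1CC=C(O[Si](C)(C)C(C)(C)C)C2(C)C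
F10 | step 19 | (3aR,7aR)-5-[(tert-butyldimethylsilyl)oxy]-4,4-dimethyl-3a,4,7,7a-tetrahydro-1H-inden-1-one | O=C1C=C[C@@H]2[C@H]1CC=C(O[Si](C)(C)C(C)(C)C)C2(C)C
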